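**Retrosynthetic overview**

1. The angelate at O3 (mixed-anhydride acylation) and the umbelliferyl ether at C11 (Mitsunobu) are cut back to drimane-3α,8α,11-triol. Its 8α-OH/8β-CH3 pair comes from an 8(12)-exo-methylene (α-epoxidation, hydride opening), and that from an 8-oxo-9-ester.
2. Ring A: the C1–C10 and C4–C5 bonds are made together by a radical [4+2] annulation of 2-bromo-2-methylpent-4-en-3-one (C1–C4, both C4 methyls, C3 carbonyl) across the C5=C10 alkene of a ring B cyclohexene.
3. Enabling feature: in ring A the C3 carbonyl carbon is bonded to quaternary C4 (a tertiary α-keto radical) and, through C2, to C1 (β-carbon of a vinyl ketone). Ring B meets ring A at a trisubstituted C5=C10 alkene, so attack at C5 leaves a tertiary C10 radical placed for 6-endo closure onto C1.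
4. Ring B is made first (Evans syn aldol, then ring-closing metathesis) with a removable N-acyl oxazolidinone at C9 that steers the annulation. Ring A is made second; the auxiliary is then cleaved and C9 is inverted through the β-keto ester.

Key step: step 5

Remark: drimane numbering is used (ring A = C1–C5 and C10, ring B = C5–C10, C11 on C9, C12 on C8); α is the face opposite the C10 methyl; the target ester is the (Z)-2-methylbut-2-enoate (angelate) written in the SMILES.

**Step 1**
Reactants: 1 (S)-4-benzyl-1,3-oxazolidin-2-one; 2 3-methylbut-3-enoic acid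
Product: 4 (4S)-4-benzyl-3-(3-methylbut-3-enoyl)-1,3-oxazolidin-2-one, via mixed pivalic anhydride 3 (not isolated)
Conditions: 2, PivCl, Et3N, THF, −20 °C; then LiCl, 1, −20 °C → rt
Reagents that add atoms: none
Why: N-Acylation of the oxazolidinone through the mixed pivalic anhydride (LiCl/Et3N protocol) occurs at the unhindered carbonyl under conditions too mild to move the β,γ-double bond into conjugation, and no stereocenter is formed.

**Step 2**
Reactants: 4 (4S)-4-benzyl-3-(3-methylbut-3-enoyl)-1,3-oxazolidin-2-one; 5 pent-4-enal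
Product: 7 (4S)-4-benzyl-3-[(2S,3R)-3-hydroxy-2-(prop-1-en-2-yl)hept-6-enoyl]-1,3-oxazolidin-2-one, via dibutylboron (Z)-enolate 6 (not isolated)
Conditions: Bu2BOTf, iPr2NEt, CH2Cl2, −78 → 0 °C; 5, −78 → 0 °C; pH 7 buffer, MeOH, H2O2
Reagents that add atoms: none
Why: Evans syn aldol reaction: the (Z)-boron enolate reacts at its α-carbon through a closed Zimmerman–Traxler transition state on the face opposite the benzyl group, which should set the carbinol carbon (future C8, R) and the α-carbon (future C9, S) syn to each other.

**Step 3**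
Reactants: 7 (4S)-4-benzyl-3-[(2S,3R)-3-hydroxy-2-(prop-1-en-2-yl)hept-6-enoyl]-1,3-oxazolidin-2-one
Product: 8 (4S)-4-benzyl-3-[(1S,6R)-6-hydroxy-2-methylcyclohex-2-ene-1-carbonyl]-1,3-oxazolidin-2-one
Conditions: second-generation Grubbs catalyst, (H2IMes)(PCy3)Cl2Ru=CHPh (3 mol %), CH2Cl2 (0.01 M), 40 °C
Reagents that add atoms: none
Why: Ring-closing metathesis of the isopropenyl and terminal vinyl groups releases ethene and closes ring B as the trisubstituted C5=C10 cyclohexene without touching the two stereocenters.

**Step 4**
Reactants: 9 2-bromo-2-methylpropanoyl bromide; 10 trimethyl(vinyl)silane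
Product: 11 2-bromo-2-methylpent-4-en-3-one
Conditions: AlBr3 (1.05 equiv), CH2Cl2, −78 → −30 °C; cold aq. NaHCO3; used at once as a cold solution
Reagents that add atoms: none
Why: Friedel–Crafts acylation of the vinylsilane at the silicon-bearing carbon (ipso substitution through the β-silyl cation) gives the vinyl ketone regiospecifically; no stereocenter is involved and the enone is used directly because it polymerises readily.

**Step 5**
Reactants: 8 (4S)-4-benzyl-3-[(1S,6R)-6-hydroxy-2-methylcyclohex-2-ene-1-carbonyl]-1,3-oxazolidin-2-one; 11 2-bromo-2-methylpent-4-en-3-one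
Product: 13 (4S)-4-benzyl-3-(8α-hydroxy-3-oxo-12-nor-9-epi-driman-11-oyl)-1,3-oxazolidin-2-one (trans-decalin; 5α-H; 10β-CH3; 9α-acyl; 8α-OH), via 2-bromo ketone 12 (not isolated)
Conditions: [Ir(dF(CF3)ppy)2(dtbbpy)]PF6 (1 mol %), LiBr, DMF, blue LEDs, rt, 11 (3 equiv) added slowly; then Zn, AcOH, rt
Reagents that add atoms: none
Why: Proposed new method: the excited iridium photocatalyst reduces the C–Br bond of 11 to the electrophilic tertiary α-keto radical (future C4), which adds to C5, the unsubstituted end of the C5=C10 alkene of 8; the nucleophilic tertiary C10 radical so formed attacks the β-carbon of the pendant vinyl ketone (future C1), and the resulting C2 α-keto radical carries the chain by abstracting bromine from 11 to give 12, whose bromine is then removed by zinc in acetic acid. The closest known reaction types are the Kharasch-type photoredox atom-transfer addition of α-bromo carbonyl compounds to alkenes and the 6-endo closures of tertiary radicals in radical polyene cyclisations. Ring A is closed in the 6-endo-trig mode, since 5-exo attack at the α-carbon of the enone is contra-polar and would give a primary radical. C5 is controlled by the C9 N-acyl oxazolidinone, which A(1,2) strain with the C10 methyl holds pseudoaxial on the α face of the cyclohexene, so that the bulky radical should enter on the β face; C10 is controlled by a chair-like transition state with the C5–C4 bond equatorial on ring B and the methyl group axial, which should give the trans ring fusion as in polyene cyclisations. The step needs addition at C5 and not at C10 (secured by the trisubstituted alkene, which yields the tertiary radical), cross-addition before self-reaction of the enone (helped by slow addition of 11, whose radical is polarity-mismatched with its own vinyl ketone) and β-face attack (secured by the auxiliary).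

**Step 6**
Reactants: 13 (4S)-4-benzyl-3-(8α-hydroxy-3-oxo-12-nor-9-epi-driman-11-oyl)-1,3-oxazolidin-2-one
Product: 14 methyl 8α-hydroxy-3-oxo-12-nor-9-epi-driman-11-oate (9α-CO2CH3)
Conditions: MeMgBr, MeOH (gives MeOMgBr), CH2Cl2, 0 °C
Reagents that add atoms: methanol (as MeOMgBr), CO
Why: Transesterification of the N-acyl oxazolidinone with bromomagnesium methoxide, helped by magnesium chelation between the cis 8-hydroxyl and the exocyclic carbonyl, should cleave the auxiliary without epimerisation or retro-aldol reaction.

**Step 7**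
Reactants: 14 methyl 8α-hydroxy-3-oxo-12-nor-9-epi-driman-11-oate
Product: 16 methyl 3,8-dioxo-12-nordriman-11-oate (9β-CO2CH3; 9α-H), via 9α-ester epimer 15 (not isolated)
Conditions: Pr4N[RuO4] (5 mol %), NMO, 4 Å MS, CH2Cl2, rt; then DBU (0.1 equiv), rt
Reagents that add atoms: none
Why: Ley–Griffith oxidation gives the β-keto ester, whose C9 then equilibrates through the enol to the thermodynamically preferred equatorial 9β-ester (9α-H) of the trans-decalin, which corrects the C9 stereocenter.

**Step 8**
Reactants: 16 methyl 3,8-dioxo-12-nordriman-11-oate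
Product: 18 methyl 3α-hydroxy-8-oxo-12-nordriman-11-oate, via sodium enolate 17 (not isolated)
Conditions: NaH (1.05 equiv), THF, 0 °C; LiBH(s-Bu)3 (L-Selectride, 1.2 equiv), −78 °C; AcOH
Reagents that add atoms: none
Why: The β-keto ester is masked as its sodium enolate so that only the C3 ketone is reduced, and the bulky hydride of L-Selectride attacks the 4,4-dimethyl ketone from the equatorial direction to give the axial 3α-alcohol (diastereoselective ketone reduction).

**Step 9**
Reactants: 18 methyl 3α-hydroxy-8-oxo-12-nordriman-11-oate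
Product: 20 methyl 3α-hydroxydrim-8(12)-en-11-oate, via β-hydroxysilane 19 (not isolated)
Conditions: Me3SiCH2MgCl (3.5 equiv), CeCl3, THF, −78 → 0 °C; then 1 M HCl, THF, rt
Reagents that add atoms: (trimethylsilyl)methylmagnesium chloride, C[Si](C)(C)C[Mg]Cl
Why: Peterson methylenation in its organocerium variant: the weakly basic cerium reagent adds to the readily enolised C8 ketone instead of deprotonating it, and acid-induced anti elimination of trimethylsilanol from the β-hydroxysilane gives the exocyclic alkene while C9 stays untouched.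

**Step 10**
Reactants: 20 methyl 3α-hydroxydrim-8(12)-en-11-oate
Product: 21 methyl 8α,12-epoxy-3α-hydroxydriman-11-oate
Conditions: m-CPBA, NaHCO3, CH2Cl2, 0 °C
Reagents that add atoms: m-CPBA, OOC(=O)c1cccc(Cl)c1
Why: Prilezhaev epoxidation of the 1,1-disubstituted alkene should occur from the α (equatorial) side because the β side is blocked by the syn-axial C10 methyl group, which sets C8 with oxygen α.

**Step 11**
Reactants: 21 methyl 8α,12-epoxy-3α-hydroxydriman-11-oate
Product: 22 drimane-3α,8α,11-triol
Conditions: LiAlH4, THF, 0 °C → reflux; Fieser work-up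
Reagents that add atoms: none
Why: Hydride opens the spiro-epoxide by SN2 attack at its CH2 carbon, which leaves the 8α tertiary alcohol beside the new 8β methyl group, and the same reagent reduces the ester to the C11 primary alcohol (LiAlH4 reduction).

**Step 12**
Reactants: 22 drimane-3α,8α,11-triol; 23 umbelliferone (7-hydroxy-2H-chromen-2-one)
Product: 24 7-[(3α,8α-dihydroxydriman-11-yl)oxy]-2H-chromen-2-one
Conditions: PPh3, DIAD, THF, 0 °C → rt
Reagents that add atoms: none
Why: Mitsunobu etherification activates only the primary C11 hydroxyl (the axial neopentyl 3α-OH and the tertiary 8α-OH are too hindered) and the acidic phenol of umbelliferone displaces it; no stereocenter is touched.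

**Step 13**
Reactants: 24 7-[(3α,8α-dihydroxydriman-11-yl)oxy]-2H-chromen-2-one; 25 angelic acid ((Z)-2-methylbut-2-enoic acid)
Product: 27 7-{[3α-(angeloyloxy)-8α-hydroxydriman-11-yl]oxy}-2H-chromen-2-one (target), via angelic 2,4,6-trichlorobenzoic anhydride 26 (not isolated)
Conditions: 25, 2,4,6-trichlorobenzoyl chloride, Et3N, toluene, rt; then 24, toluene, 80 °C
Reagents that add atoms: none
Why: Yamaguchi-type esterification through the mixed 2,4,6-trichlorobenzoic anhydride acylates the hindered secondary 3α-hydroxyl with retention at C3 (the C–O bond is not broken), leaves the tertiary 8-hydroxyl untouched and is run without nucleophilic catalyst to keep the (Z)-geometry of the angeloyl group.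

**Compound list**

1 | (S)-4-benzyl-1,3-oxazolidin-2-one | O=C1N[C@@H](Cc2ccccc2)CO1 | starting material
2 | 3-methylbut-3-enoic acid | C=C(C)CC(=O)O | starting material
3 | 3-methylbut-3-enoic pivalic anhydride | C=C(C)CC(=O)OC(=O)C(C)(C)C | intermediate
4 | (4S)-4-benzyl-3-(3-methylbut-3-enoyl)-1,3-oxazolidin-2-one | C=C(C)CC(=O)N1C(=O)OC[C@@H]1Cc1ccccc1 | intermediate
5 | pent-4-enal | C=CCCC=O | starting material
6 | dibutylboron (Z)-enolate of 4 | C=C(C)/C=C(\OB(CCCC)CCCC)N1C(=O)OC[C@@H]1Cc1ccccc1 | intermediate
7 | (4S)-4-benzyl-3-[(2S,3R)-3-hydroxy-2-(prop-1-en-2-yl)hept-6-enoyl]-1,3-oxazolidin-2-one | C=CCC[C@@H](O)[C@H](C(C)=C)C(=O)N1C(=O)OC[C@@H]1Cc1ccccc1 | intermediate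
8 | (4S)-4-benzyl-3-[(1S,6R)-6-hydroxy-2-methylcyclohex-2-ene-1-carbonyl]-1,3-oxazolidin-2-one | CC1=CCC[C@@H](O)[C@H]1C(=O)N1C(=O)OC[C@@H]1Cc1ccccc1 | intermediate
9 | 2-bromo-2-methylpropanoyl bromide | CC(C)(Br)C(=O)Br | starting material
10 | trimethyl(vinyl)silane | C=C[Si](C)(C)C | starting material
11 | 2-bromo-2-methylpent-4-en-3-one | C=CC(=O)C(C)(C)Br | intermediate
12 | 2-bromo derivative of 13 (C2 epimers) | O=C1C(Br)C[C@]2(C)[C@H](C(=O)N3C(=O)OC[C@@H]3Cc3ccccc3)[C@H](O)CC[C@H]2C1(C)C | intermediate
13 | (4S)-4-benzyl-3-(8α-hydroxy-3-oxo-12-nor-9-epi-driman-11-oyl)-1,3-oxazolidin-2-one | O=C1CC[C@]2(C)[C@H](C(=O)N3C(=O)OC[C@@H]3Cc3ccccc3)[C@H](O)CC[C@H]2C1(C)C | intermediate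
14 | methyl 8α-hydroxy-3-oxo-12-nor-9-epi-driman-11-oate | O=C1CC[C@]2(C)[C@H](C(=O)OC)[C@H](O)CC[C@H]2C1(C)C | intermediate
15 | methyl 3,8-dioxo-12-nor-9-epi-driman-11-oate (9α-ester) | O=C1CC[C@]2(C)[C@H](C(=O)OC)C(=O)CC[C@H]2C1(C)C | intermediate
16 | methyl 3,8-dioxo-12-nordriman-11-oate (9β-ester) | O=C1CC[C@]2(C)[C@@H](C(=O)OC)C(=O)CC[C@H]2C1(C)C | intermediate
17 | sodium enolate of 16 (C8–O−, C8=C9) | O=C1CC[C@]2(C)C(C(=O)OC)=C([O-])CC[C@H]2C1(C)C.[Na+] | intermediate
18 | methyl 3α-hydroxy-8-oxo-12-nordriman-11-oate | O[C@@H]1CC[C@]2(C)[C@@H](C(=O)OC)C(=O)CC[C@H]2C1(C)C | intermediate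
19 | methyl 3α,8-dihydroxy-8-[(trimethylsilyl)methyl]-12-nordriman-11-oate (C8 epimers) | O[C@@H]1CC[C@]2(C)[C@@H](C(=O)OC)C(O)(C[Si](C)(C)C)CC[C@H]2C1(C)C | intermediate
20 | methyl 3α-hydroxydrim-8(12)-en-11-oate | O[C@@H]1CC[C@]2(C)[C@@H](C(=O)OC)C(=C)CC[C@H]2C1(C)C | intermediate
21 | methyl 8α,12-epoxy-3α-hydroxydriman-11-oate | O[C@@H]1CC[C@]2(C)[C@@H](C(=O)OC)[C@@]3(CO3)CC[C@H]2C1(C)C | intermediate
22 | drimane-3α,8α,11-triol | O[C@@H]1CC[C@]2(C)[C@@H](CO)[C@](C)(O)CC[C@H]2C1(C)C | intermediate
23 | umbelliferone | Oc1ccc2ccc(=O)oc2c1 | starting material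
24 | 7-[(3α,8α-dihydroxydriman-11-yl)oxy]-2H-chromen-2-one | O[C@@H]1CC[C@]2(C)[C@@H](COc3ccc4ccc(=O)oc4c3)[C@](C)(O)CC[C@H]2C1(C)C | intermediate
25 | angelic acid | C/C=C(/C)C(=O)O | starting material
26 | angelic 2,4,6-trichlorobenzoic anhydride | C/C=C(/C)C(=O)OC(=O)c1c(Cl)cc(Cl)cc1Cl | intermediate
27 | 7-{[3α-(angeloyloxy)-8α-hydroxydriman-11-yl]oxy}-2H-chromen-2-one | C/C=C(/C)C(=O)O[C@@H]1CC[C@]2(C)[C@@H](COc3ccc4ccc(=O)oc4c3)[C@](C)(O)CC[C@H]2C1(C)C | target

**Totals**

Total step count: 13. Longest linear sequence: 12 steps (steps 1–3 and 5–13; step 4 makes the annulation partner).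

**Steps most likely to fail**

Step 5 (bears the label Proposed new method). The tertiary α-keto radical may add too slowly to the hindered ring alkene, so that oligomerisation of the vinyl ketone or premature halogen transfer takes over. Facial selectivity at C5 may be poor, or part of the material may close to the cis-fused ring. The fallback uses known reactions and separates the two bond formations with the acceptor masked; it sets out from 9 and 8 and comes back at 13. Friedel–Crafts acylation of ethene with 9 (AlBr3, CH2Cl2, −20 °C) should give 2,5-dibromo-2-methylpentan-3-one F1. A Kharasch atom-transfer addition of F1 to 8 (CuBr, tris(2-pyridylmethyl)amine, or the photoredox conditions of step 5) should give the open-chain tertiary C10 bromide with the ketone side chain on C5 F2, because no enone is present to trap the C10 radical. Et3N then eliminates HBr from the β-bromo ketone to unmask the vinyl ketone F3. Finally Bu3SnH/AIBN in benzene at 80 °C under high dilution generates the C10 radical, which closes ring A by the known 6-endo cyclisation onto the enone to give 13.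

Step 13. Acylation of the axial 3α-hydroxyl next to the gem-dimethyl group may be sluggish, and the activated angeloyl unit may isomerise from (Z) to (E) on prolonged heating. The fallback builds the (Z)-alkene on the alcohol instead of transferring it; it sets out from 24 and comes back at 27. Esterification of 24 with 2-[bis(2,2,2-trifluoroethoxy)phosphoryl]propanoic acid (DCC, DMAP, CH2Cl2) should give the 3α-phosphonopropanoate F4. Still–Gennari olefination of F4 with acetaldehyde (KN(SiMe3)2, 18-crown-6, THF, −78 °C) should then give the (Z)-2-methylbut-2-enoate 27.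

Step 12. Substitution at the β-branched C11 carbon may be slow, so that loss of the activated hydroxyl by elimination or by ring closure with the 8-hydroxyl competes. The fallback forms the C–O bond at the aryl carbon instead; it sets out from 22 and comes back at 24. Palladium-catalysed C–O coupling of the primary alcohol of 22 with commercial 7-bromo-2H-chromen-2-one (Pd2(dba)3, RockPhos, Cs2CO3, toluene, 90 °C) should give 24 without any substitution at C11.

**Further compounds**

F1 | step 5 | 2,5-dibromo-2-methylpentan-3-one | CC(C)(Br)C(=O)CCBr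
F2 | step 5 | open-chain Kharasch adduct of 8 (C10 tertiary bromide, C10 epimers; 5-bromo-2-methyl-3-oxopentan-2-yl group β on C5) | CC1(Br)[C@H](C(=O)N2C(=O)OC[C@@H]2Cc2ccccc2)[C@H](O)CC[C@H]1C(C)(C)C(=O)CCBr
F3 | step 5 | vinyl ketone from F2 (C10 tertiary bromide; 2-methyl-3-oxopent-4-en-2-yl group β on C5) | CC1(Br)[C@H](C(=O)N2C(=O)OC[C@@H]2Cc2ccccc2)[C@H](O)CC[C@H]1C(C)(C)C(=O)C=C
F4 | step 13 | 3α-{2-[bis(2,2,2-trifluoroethoxy)phosphoryl]propanoyloxy} derivative of 24 | CC(C(=O)O[C@@H]1CC[C@]2(C)[C@@H](COc3ccc4ccc(=O)oc4c3)[C@](C)(O)CC[C@H]2C1(C)C)P(=O)(OCC(F)(F)F)OCC(F)(F)F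
F0 | step 12 | none | none
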